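**Plan**

- Numbering (azulene): ring A is C1, C2, C3 (carbinol, isopropyl), C3a (H), C8a (quaternary, methyl); ring B is C3a, C4 (ester oxygen), C5, C6 (methyl), C7, C8, C8a.
- Retrosynthetic cuts, in order: the vanilloyl C4–O acyl bond; the C3–isopropyl bond (Grignard on a C3 ketone); the C4–O and C3a–H bonds (syn hydration of a C3a=C4 alkene); the C6 methyl back to CO2Me; the C8–C8a bond of ring B; last the cyclopropane bonds C4–C6 and C5–C6 (carbenoid C6 plus a vinyl group).
- Enabling feature: ring B holds C6=C7 one CH2 (C5) away from C4, and the cis pair H-3a/O-4 is the trace of a C3a=C4 alkene. Ring B is therefore a cyclohepta-1,4-diene, and its allylic C8–C8a bond is the one formed when a cis-dialkenylcyclopropane C4–C5–C6 (alkenes C7=C8 and ring A's C3a=C8a) relaxes.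
- Forward order: ring A from 3-methylcyclopent-2-enone (iodination, ketal, vinylation); cyclopropane from a rhodium vinylcarbenoid; ring B and the quaternary C8a by the strain-releasing [3,3] shift; then hydroboration, ester-to-methyl reduction, ketone release, isopropyl addition, acylation.
- Stereochemistry: the chiral rhodium catalyst sets the cyclopropane (1S,2S); the boat transition state transfers this to C8a (R); C3a and C4 come from hydroboration anti to the 8a-methyl; C3 from Grignard attack anti to the methyl and to the C3a–C4 bond.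
- Helpers removed later: the CO2Me group (carbenoid acceptor, then shield of C6=C7 against borane, finally reduced to CH3), the cyclopropane, the C3 dioxolane and the phenol acetate.

Key step: step 6

Assumption: with diene 5 the rhodium prolinate catalyst follows its usual sense of induction for donor/acceptor carbenoids and terminal alkenes (Rh2(S-DOSP)4 with methyl phenyldiazoacetate and styrene leads to the (1R,2S)-cyclopropane), so Rh2(S-DOSP)4 should give (1S,2S)-8; if the sense is opposite, the mirror-image catalyst is used.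

**Route**

Step 1
Reactants: 1 3-methylcyclopent-2-en-1-one
Product: 2 2-iodo-3-methylcyclopent-2-en-1-one
Conditions: I2, pyridine, CH2Cl2, 0 °C to rt
Reagents that add atoms: iodine, II
Why: α-Iodination of the enone by the pyridine-mediated addition–iodination–elimination sequence (Baylis–Hillman-like) places iodine at C2, a known reaction of β-alkyl cyclopentenones.

Step 2
Reactants: 2 2-iodo-3-methylcyclopent-2-en-1-one
Product: 3 6-iodo-7-methyl-1,4-dioxaspiro[4.4]non-6-ene
Conditions: HOCH2CH2OH, p-TsOH·H2O (cat.), benzene, reflux, Dean–Stark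
Reagents that add atoms: ethylene glycol, OCCO
Why: Acid-catalysed ketalization with azeotropic removal of water; the α-halogen disfavours double-bond migration, so the allylic dioxolane should form as it does for other 2-halocycloalkenones.

Step 3
Reactants: 3 6-iodo-7-methyl-1,4-dioxaspiro[4.4]non-6-ene; 4 4,4,5,5-tetramethyl-2-vinyl-1,3,2-dioxaborolane
Product: 5 6-ethenyl-7-methyl-1,4-dioxaspiro[4.4]non-6-ene
Conditions: PdCl2(dppf) (5 mol %), K3PO4, 1,4-dioxane/H2O, 80 °C
Reagents that add atoms: none
Why: Suzuki–Miyaura coupling of the alkenyl iodide with the vinyl boronate under basic conditions that leave the ketal intact should give the 1-vinylcyclopentene diene.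

Step 4
Reactants: 6 methyl but-3-enoate
Product: 7 methyl 2-diazobut-3-enoate
Conditions: p-ABSA, DBU, MeCN, 0 °C; cold pentane work-up, used at once
Reagents that add atoms: 4-acetamidobenzenesulfonyl azide (p-ABSA), CC(=O)Nc1ccc(cc1)S(=O)(=O)N=[N+]=[N-]
Why: Regitz diazo transfer to the methylene activated by both the ester and the vinyl group gives the vinyldiazoacetate, which is kept cold and used immediately because it cyclizes to a pyrazole on standing.

Step 5
Reactants: 5 6-ethenyl-7-methyl-1,4-dioxaspiro[4.4]non-6-ene; 7 methyl 2-diazobut-3-enoate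
Product: 8 methyl (1S,2S)-1-ethenyl-2-(7-methyl-1,4-dioxaspiro[4.4]non-6-en-6-yl)cyclopropane-1-carboxylate
Conditions: Rh2(S-DOSP)4 [dirhodium tetrakis((S)-N-(4-dodecylbenzenesulfonyl)prolinate)] (1 mol %), hexanes, −78 to −20 °C, slow addition of 7; cold filtration through silica
Reagents that add atoms: none
Why: Rhodium donor/acceptor vinylcarbenoid cyclopropanation of the terminal alkene of the diene (the tetrasubstituted ring alkene is inert); end-on approach of the alkene places the carbenoid vinyl group cis to the cyclopentenyl group, and the chiral prolinate catalyst selects the carbenoid face, so both cyclopropane stereocenters should be set together, with the nonpolar solvent suppressing vinylogous reactivity.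

Step 6
Reactants: 8 methyl (1S,2S)-1-ethenyl-2-(7-methyl-1,4-dioxaspiro[4.4]non-6-en-6-yl)cyclopropane-1-carboxylate
Product: 9 methyl (8aR)-3,3-(ethylenedioxy)-8a-methyl-1,2,3,5,8,8a-hexahydroazulene-6-carboxylate
Conditions: toluene (degassed), base-washed glassware, 110 °C
Reagents that add atoms: none
Why: Thermal [3,3]-sigmatropic (Cope) rearrangement of the cis-1,2-dialkenylcyclopropane: through a boat transition state with both alkenes folded over the three-membered ring, the vinyl terminus (future C8) bonds to the methyl-bearing terminus of the ring A alkene (future C8a) while the cyclopropane bond between the future C4 and C6 breaks, and release of roughly 27 kcal/mol of ring strain makes the step irreversible. The closest known reaction type is the divinylcyclopropane–cycloheptadiene rearrangement as it occurs in formal [4+3] cycloadditions of rhodium vinylcarbenoids with 1-vinylcycloalkenes, including cases that create a methyl-substituted quaternary ring-fusion carbon. Ring B is closed by this concerted six-electron shift, suprafacial on both allyl halves (a four-carbon ring expansion of the cyclopropane, not an ionic or radical exo/endo cyclization), and the boat geometry delivers both new double bonds (C3a=C4 and C6=C7) cis, as the seven-membered ring requires. The only new stereocenter, C8a, is set by chirality transfer: in the (1S,2S)-cyclopropane only one face of the tetrasubstituted C3a=C8a alkene can reach C8, which should give 8aR as the two cyclopropane stereocenters become sp2 carbons. The selectivity needed is the concerted path over homolytic opening of the cyclopropane (one-centre epimerization would erode enantiomeric purity) and over acid-induced loss of the ketal; the cis relation of the alkenyl groups fixed in step 5 and the acceptor ester keep the pericyclic barrier, raised by the methyl group that points toward the ring CH2, within reach at about 110 °C, and base-washed glassware protects the ketal.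

Step 7
Reactants: 9 methyl (8aR)-3,3-(ethylenedioxy)-8a-methyl-1,2,3,5,8,8a-hexahydroazulene-6-carboxylate
Product: 11 methyl (3aS,4S,8aR)-3,3-(ethylenedioxy)-4-hydroxy-8a-methyl-1,2,3,3a,4,5,8,8a-octahydroazulene-6-carboxylate, via C4 alkylborane 10 (not isolated)
Conditions: BH3·THF, THF, 0 °C to rt; then NaBO3·4H2O, H2O, rt
Reagents that add atoms: borane (as BH3·THF; boron only in 10), B; sodium perborate (hydroxyl oxygen), [Na+].[Na+].O[B-]1(O)OO[B-](O)(O)OO1
Why: Hydroboration–oxidation: borane should add to the electron-rich trisubstituted C3a=C4 alkene faster than to the ester-deactivated C6=C7 alkene, with boron at the less substituted C4; syn addition from the convex face anti to the pseudo-axial 8a-methyl sets H-3a and the C4 oxygen cis to each other and trans to the methyl (trans ring fusion), and perborate oxidizes the C–B bond with retention without hydrolysing the ester.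

Step 8
Reactants: 11 methyl (3aS,4S,8aR)-3,3-(ethylenedioxy)-4-hydroxy-8a-methyl-1,2,3,3a,4,5,8,8a-octahydroazulene-6-carboxylate
Product: 12 (3aS,4S,8aR)-3,3-(ethylenedioxy)-6-(hydroxymethyl)-8a-methyl-1,2,3,3a,4,5,8,8a-octahydroazulen-4-ol
Conditions: i-Bu2AlH (3.5 equiv), CH2Cl2, −78 to 0 °C; aqueous KNaC4H4O6 (potassium sodium tartrate) work-up
Reagents that add atoms: none
Why: 1,2-Reduction of the α,β-unsaturated ester by diisobutylaluminium hydride gives the allylic alcohol; the ketal and the ring alkene are inert at low temperature.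

Step 9
Reactants: 12 (3aS,4S,8aR)-3,3-(ethylenedioxy)-6-(hydroxymethyl)-8a-methyl-1,2,3,3a,4,5,8,8a-octahydroazulen-4-ol
Product: 14 (3aS,4S,8aR)-3,3-(ethylenedioxy)-6,8a-dimethyl-1,2,3,3a,4,5,8,8a-octahydroazulen-4-ol, via primary allylic mesylate 13 (not isolated)
Conditions: MsCl (1.1 equiv), Et3N, THF, −40 °C; then LiEt3BH, −40 to 0 °C
Reagents that add atoms: methanesulfonyl chloride (sulfonyl group only in 13), CS(=O)(=O)Cl
Why: The unhindered primary allylic hydroxyl should be sulfonylated in preference to the hindered secondary one, and SN2 hydride displacement by LiEt3BH (direct substitution is favoured over SN2' for primary allylic sulfonates) turns CH2OH into the C6 methyl.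

Step 10
Reactants: 14 (3aS,4S,8aR)-3,3-(ethylenedioxy)-6,8a-dimethyl-1,2,3,3a,4,5,8,8a-octahydroazulen-4-ol
Product: 15 (3aS,4S,8aR)-4-hydroxy-6,8a-dimethyl-2,3a,4,5,8,8a-hexahydroazulen-3(1H)-one
Conditions: PPTS, acetone/H2O, 40 °C
Reagents that add atoms: water, O
Why: Mild acid-catalysed hydrolysis (transketalization) of the dioxolane frees the C3 ketone; the weak acid and low temperature are chosen to avoid enolization at C3a and dehydration of the β-hydroxy ketone.

Step 11
Reactants: 15 (3aS,4S,8aR)-4-hydroxy-6,8a-dimethyl-2,3a,4,5,8,8a-hexahydroazulen-3(1H)-one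
Product: 16 (3R,3aS,4S,8aR)-6,8a-dimethyl-3-(propan-2-yl)-1,2,3,3a,4,5,8,8a-octahydroazulene-3,4-diol (jaeschkeanadiol)
Conditions: i-PrMgCl (3.5 equiv), LaCl3·2LiCl, THF, −20 to 0 °C; aq NH4Cl
Reagents that add atoms: isopropylmagnesium chloride, CC(C)[Mg]Cl
Why: Lanthanide-promoted Grignard 1,2-addition to the enolizable cyclopentanone (the Lewis acid suppresses enolization, β-hydride reduction and retro-aldol); the nucleophile should enter from the face anti to both the axial 8a-methyl and the C3a–C4 bond, placing isopropyl cis to H-3a and the hydroxyl cis to the methyl (3R).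

Step 12
Reactants: 16 (3R,3aS,4S,8aR)-6,8a-dimethyl-3-(propan-2-yl)-1,2,3,3a,4,5,8,8a-octahydroazulene-3,4-diol; 17 4-acetoxy-3-methoxybenzoic acid
Product: 18 (3R,3aS,4S,8aR)-3-hydroxy-6,8a-dimethyl-3-(propan-2-yl)-1,2,3,3a,4,5,8,8a-octahydroazulen-4-yl 4-acetoxy-3-methoxybenzoate
Conditions: EDC·HCl, DMAP (cat.), CH2Cl2, rt
Reagents that add atoms: none
Why: Steglich esterification should acylate only the secondary C4 hydroxyl, the tertiary C3 hydroxyl being inert, while the acetate on the phenol prevents self-condensation of the acid.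

Step 13
Reactants: 18 (3R,3aS,4S,8aR)-3-hydroxy-6,8a-dimethyl-3-(propan-2-yl)-1,2,3,3a,4,5,8,8a-octahydroazulen-4-yl 4-acetoxy-3-methoxybenzoate
Product: 19 teferin, (3R,3aS,4S,8aR)-3-hydroxy-6,8a-dimethyl-3-(propan-2-yl)-1,2,3,3a,4,5,8,8a-octahydroazulen-4-yl 4-hydroxy-3-methoxybenzoate
Conditions: pyrrolidine, CH2Cl2, 0 °C to rt
Reagents that add atoms: none
Why: Chemoselective aminolysis of the aryl acetate (an activated phenyl ester) by pyrrolidine should leave the hindered secondary benzoate and the tertiary alcohol untouched.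

**Compound list**

1 | 3-methylcyclopent-2-en-1-one | CC1=CC(=O)CC1 | starting material
2 | 2-iodo-3-methylcyclopent-2-en-1-one | CC1=C(I)C(=O)CC1 | intermediate
3 | 6-iodo-7-methyl-1,4-dioxaspiro[4.4]non-6-ene | CC1=C(I)C2(CC1)OCCO2 | intermediate
4 | 4,4,5,5-tetramethyl-2-vinyl-1,3,2-dioxaborolane | C=CB1OC(C)(C)C(C)(C)O1 | starting material
5 | 6-ethenyl-7-methyl-1,4-dioxaspiro[4.4]non-6-ene | C=CC1=C(C)CCC12OCCO2 | intermediate
6 | methyl but-3-enoate | C=CCC(=O)OC | starting material
7 | methyl 2-diazobut-3-enoate | C=CC(=[N+]=[N-])C(=O)OC | intermediate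
8 | methyl (1S,2S)-1-ethenyl-2-(7-methyl-1,4-dioxaspiro[4.4]non-6-en-6-yl)cyclopropane-1-carboxylate (alkenyl groups cis) | COC(=O)[C@]1(C=C)C[C@H]1C2=C(C)CCC23OCCO3 | intermediate
9 | methyl (8aR)-3,3-(ethylenedioxy)-8a-methyl-1,2,3,5,8,8a-hexahydroazulene-6-carboxylate | COC(=O)C1=CC[C@@]2(C)CCC3(OCCO3)C2=CC1 | intermediate
10 | C4 alkylborane of 9 (boron and H-3a cis, both trans to the 8a-methyl) | B[C@H]1CC(C(=O)OC)=CC[C@@]2(C)CCC3(OCCO3)[C@H]12 | intermediate
11 | methyl (3aS,4S,8aR)-3,3-(ethylenedioxy)-4-hydroxy-8a-methyl-1,2,3,3a,4,5,8,8a-octahydroazulene-6-carboxylate | O[C@H]1CC(C(=O)OC)=CC[C@@]2(C)CCC3(OCCO3)[C@H]12 | intermediate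
12 | (3aS,4S,8aR)-3,3-(ethylenedioxy)-6-(hydroxymethyl)-8a-methyl-1,2,3,3a,4,5,8,8a-octahydroazulen-4-ol | O[C@H]1CC(CO)=CC[C@@]2(C)CCC3(OCCO3)[C@H]12 | intermediate
13 | primary allylic methanesulfonate of 12 | O[C@H]1CC(COS(C)(=O)=O)=CC[C@@]2(C)CCC3(OCCO3)[C@H]12 | intermediate
14 | (3aS,4S,8aR)-3,3-(ethylenedioxy)-6,8a-dimethyl-1,2,3,3a,4,5,8,8a-octahydroazulen-4-ol | O[C@H]1CC(C)=CC[C@@]2(C)CCC3(OCCO3)[C@H]12 | intermediate
15 | (3aS,4S,8aR)-4-hydroxy-6,8a-dimethyl-2,3a,4,5,8,8a-hexahydroazulen-3(1H)-one | O[C@H]1CC(C)=CC[C@@]2(C)CCC(=O)[C@H]12 | intermediate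
16 | (3R,3aS,4S,8aR)-6,8a-dimethyl-3-(propan-2-yl)-1,2,3,3a,4,5,8,8a-octahydroazulene-3,4-diol (jaeschkeanadiol) | O[C@H]1CC(C)=CC[C@@]2(C)CC[C@@](O)(C(C)C)[C@H]12 | intermediate
17 | 4-acetoxy-3-methoxybenzoic acid | COc1cc(C(=O)O)ccc1OC(C)=O | starting material
18 | (3R,3aS,4S,8aR)-3-hydroxy-6,8a-dimethyl-3-(propan-2-yl)-1,2,3,3a,4,5,8,8a-octahydroazulen-4-yl 4-acetoxy-3-methoxybenzoate | COc1cc(C(=O)O[C@H]2CC(C)=CC[C@@]3(C)CC[C@@](O)(C(C)C)[C@H]23)ccc1OC(C)=O | intermediate
19 | teferin | COc1cc(C(=O)O[C@H]2CC(C)=CC[C@@]3(C)CC[C@@](O)(C(C)C)[C@H]23)ccc1O | target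

**Count**

Total steps: 13. Longest linear sequence: 12 (steps 1–3 and 5–13; step 4 makes the diazo partner).

**Steps most likely to fail, with fallbacks**

Step 7. What may go wrong: borane reduces or hydroborates the conjugated ester, or adds to C3a=C4 from the face syn to the 8a-methyl, so that the cis-fused C3a/C4 epimer forms. Fallback, from 9 back to 16: the C4 oxygen is brought in by conjugate (nucleophilic) epoxidation instead of hydroboration. Hydrolysis of the ketal of 9 (PPTS, acetone/H2O) gives the cross-conjugated dienone methyl (8aR)-8a-methyl-3-oxo-1,2,3,5,8,8a-hexahydroazulene-6-carboxylate F5. Weitz–Scheffer epoxidation (t-BuOOH, DBU) attacks only the enone, from the face anti to the methyl, to give the 3a,4-epoxy ketone F6. SmI2 (THF/MeOH, −78 °C) cleaves the α C–O bond, and protonation of the samarium enolate anti to the methyl gives methyl (3aS,4S,8aR)-4-hydroxy-8a-methyl-3-oxo-1,2,3,3a,4,5,8,8a-octahydroazulene-6-carboxylate F7. i-PrMgCl with LaCl3·2LiCl adds to the ketone in preference to the enoate to give methyl (3R,3aS,4S,8aR)-3,4-dihydroxy-8a-methyl-3-(propan-2-yl)-1,2,3,3a,4,5,8,8a-octahydroazulene-6-carboxylate F8. i-Bu2AlH gives (3R,3aS,4S,8aR)-6-(hydroxymethyl)-8a-methyl-3-(propan-2-yl)-1,2,3,3a,4,5,8,8a-octahydroazulene-3,4-diol F9. MsCl/Et3N and then LiEt3BH, through the primary allylic methanesulfonate F10, lead to 16.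

Step 5. What may go wrong: the labile diazo ester is consumed by electrocyclization to a pyrazole and by carbene dimerization before transfer, and facial discrimination by the catalyst next to the bulky ketal is incomplete, so that 8 forms in low amount or low enantiomeric purity. Fallback, from 5 back to 9: stereocontrol is moved from the catalyst to a covalently bound auxiliary. But-3-enoic acid is esterified with (S)-pantolactone (DCC, DMAP cat.) to (3S)-4,4-dimethyl-2-oxooxolan-3-yl but-3-enoate F1. Diazo transfer (p-ABSA, DBU) gives (3S)-4,4-dimethyl-2-oxooxolan-3-yl 2-diazobut-3-enoate F2. With achiral Rh2(O2CC7H15)4 in hexanes, 5 is cyclopropanated to (3S)-4,4-dimethyl-2-oxooxolan-3-yl (1S,2S)-1-ethenyl-2-(7-methyl-1,4-dioxaspiro[4.4]non-6-en-6-yl)cyclopropane-1-carboxylate F3, whose diastereomers can be separated (the enantiomeric auxiliary is taken if the sense of induction requires it). Heating as in step 6 gives the pantolactonyl ester of the bicyclic acid F4, and transesterification (NaOMe, MeOH, 0 °C) returns 9.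

Step 11. What may go wrong: enolization of the C3 ketone with loss of the C3a configuration, β-hydride reduction by the secondary Grignard reagent, or retro-aldol opening of ring B from the C4 alkoxide, in place of addition. Fallback, from 15 back to 16: a smaller alkenyl nucleophile that does not reduce ketones is added and then saturated. Isopropenylmagnesium bromide with LaCl3·2LiCl (THF, −20 °C) gives (3S,3aS,4S,8aR)-6,8a-dimethyl-3-(prop-1-en-2-yl)-1,2,3,3a,4,5,8,8a-octahydroazulene-3,4-diol F11. Its 1,1-disubstituted alkene is then hydrogenated selectively over the trisubstituted ring alkene (H2, RhCl(PPh3)3, benzene) to give 16.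

**Further compounds**

F1 | step 5 | (3S)-4,4-dimethyl-2-oxooxolan-3-yl but-3-enoate | C=CCC(=O)O[C@@H]1C(=O)OCC1(C)C
F2 | step 5 | (3S)-4,4-dimethyl-2-oxooxolan-3-yl 2-diazobut-3-enoate | C=CC(=[N+]=[N-])C(=O)O[C@@H]1C(=O)OCC1(C)C
F3 | step 5 | (3S)-4,4-dimethyl-2-oxooxolan-3-yl (1S,2S)-1-ethenyl-2-(7-methyl-1,4-dioxaspiro[4.4]non-6-en-6-yl)cyclopropane-1-carboxylate | O=C(O[C@@H]1C(=O)OCC1(C)C)[C@]2(C=C)C[C@H]2C3=C(C)CCC34OCCO4
F4 | step 5 | (3S)-4,4-dimethyl-2-oxooxolan-3-yl (8aR)-3,3-(ethylenedioxy)-8a-methyl-1,2,3,5,8,8a-hexahydroazulene-6-carboxylate | O=C(O[C@@H]1C(=O)OCC1(C)C)C2=CC[C@@]3(C)CCC4(OCCO4)C3=CC2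
F5 | step 7 | methyl (8aR)-8a-methyl-3-oxo-1,2,3,5,8,8a-hexahydroazulene-6-carboxylate | COC(=O)C1=CC[C@@]2(C)CCC(=O)C2=CC1
F6 | step 7 | methyl 3a,4-epoxy-8a-methyl-3-oxo-1,2,3,3a,4,5,8,8a-octahydroazulene-6-carboxylate (epoxide oxygen trans to the 8a-methyl, 8aR) | O1[C@H]2CC(C(=O)OC)=CC[C@@]3(C)CCC(=O)[C@]123
F7 | step 7 | methyl (3aS,4S,8aR)-4-hydroxy-8a-methyl-3-oxo-1,2,3,3a,4,5,8,8a-octahydroazulene-6-carboxylate | O[C@H]1CC(C(=O)OC)=CC[C@@]2(C)CCC(=O)[C@H]12
F8 | step 7 | methyl (3R,3aS,4S,8aR)-3,4-dihydroxy-8a-methyl-3-(propan-2-yl)-1,2,3,3a,4,5,8,8a-octahydroazulene-6-carboxylate | O[C@H]1CC(C(=O)OC)=CC[C@@]2(C)CC[C@@](O)(C(C)C)[C@H]12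
F9 | step 7 | (3R,3aS,4S,8aR)-6-(hydroxymethyl)-8a-methyl-3-(propan-2-yl)-1,2,3,3a,4,5,8,8a-octahydroazulene-3,4-diol | O[C@H]1CC(CO)=CC[C@@]2(C)CC[C@@](O)(C(C)C)[C@H]12
F10 | step 7 | primary allylic methanesulfonate of F9 | O[C@H]1CC(COS(C)(=O)=O)=CC[C@@]2(C)CC[C@@](O)(C(C)C)[C@H]12
F11 | step 11 | (3S,3aS,4S,8aR)-6,8a-dimethyl-3-(prop-1-en-2-yl)-1,2,3,3a,4,5,8,8a-octahydroazulene-3,4-diol | O[C@H]1CC(C)=CC[C@@]2(C)CC[C@@](O)(C(C)=C)[C@H]12
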